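The route makes both azulenes instead of attaching them. At C2 and at C6 of the indenone each azulene is held by a five-membered-ring carbon whose ring neighbours are a CH and the fusion carbon adjoining the methyl-bearing seven-ring carbon. Disconnecting, in each azulene, the bond from that carbon to the fusion carbon and the bond from the CH to the methyl-bearing five-ring carbon leaves an enol ether arm on the indenone and C8a/C3 of 5-isopropyl-3,8-dimethyl-2H-cyclohepta[b]furan-2-one. One twofold thermal [8+2] cycloaddition, with loss of CO2 and ethanol, thus forms four C–C bonds and both five-membered rings. The precursor is a 3,7-dimethylindenone with (E)-2-ethoxyvinyl arms at C2 and C6 and its C4 aldehyde masked as a dioxolane.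

Key step: step 12

Assumption (stereochemistry): the target has no stereocentre; the indanones of steps 1 to 4 are racemic at C3, a centre that disappears on indenone formation, and rotation about the two azulene–indenone bonds is left unspecified.

Assumption (twofold steps): the numbered mono-products are the ones expected to form first (C2–Br before C6–Br in the coupling, the C6 arm before the C2 arm in the cycloaddition); the reverse order would give the same products.

Remark on the order of events: the C4 aldehyde stays free through both brominations, which release HBr, and is acetalised only afterwards.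

**Indenone core**

Step 1
Reactants: 1 4-bromotoluene; 2 (E)-crotonoyl chloride
Product: 4 rac-4-bromo-3,7-dimethyl-2,3-dihydro-1H-inden-1-one, via (E)-aryl propenyl ketone 3 (not isolated)
Conditions: AlCl3 (2.5 equiv), ClCH2CH2Cl, 0 °C to rt, then 60 °C
Reagents that add atoms: none
Why: Friedel–Crafts acylation should occur ortho to the activating methyl group (meta to bromine), and the AlCl3-bound aryl propenyl ketone then closes by Nazarov-type cyclisation onto the only free ortho carbon, the usual one-pot indanone synthesis from arenes and α,β-unsaturated acid chlorides; C3 is formed racemic and is erased in step 4.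

Step 2
Reactants: 4 rac-4-bromo-3,7-dimethyl-2,3-dihydro-1H-inden-1-one
Product: 5 rac-3,7-dimethyl-1-oxo-2,3-dihydro-1H-indene-4-carbaldehyde
Conditions: Pd(OAc)2 (1 mol %), di(1-adamantyl)-n-butylphosphine (3 mol %), TMEDA (1 equiv), CO/H2 (1:1, 5 bar), toluene, 100 °C
Reagents that add atoms: carbon monoxide, [C-]#[O+]
Why: Palladium-catalysed reductive carbonylation of aryl bromides (oxidative addition, CO insertion, hydrogenolysis of the acyl–palladium species) tolerates ketones and should turn C4–Br directly into C4–CHO.

Step 3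
Reactants: 5 rac-3,7-dimethyl-1-oxo-2,3-dihydro-1H-indene-4-carbaldehyde
Product: 6 rac-6-bromo-3,7-dimethyl-1-oxo-2,3-dihydro-1H-indene-4-carbaldehyde
Conditions: AlCl3 (3.5 equiv), Br2 (1.05 equiv), ClCH2CH2Cl, 0 °C to rt, dark
Reagents that add atoms: bromine, BrBr
Why: Electrophilic aromatic bromination under swamping-catalyst conditions, in which both carbonyl groups are tied up as AlCl3 complexes so that enolisation is suppressed, should go to C6, the one ring position that is ortho to the C7 methyl, para to the C3a alkyl carbon and meta to both acyl groups.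

Step 4
Reactants: 6 rac-6-bromo-3,7-dimethyl-1-oxo-2,3-dihydro-1H-indene-4-carbaldehyde
Product: 8 2,6-dibromo-3,7-dimethyl-1-oxo-1H-indene-4-carbaldehyde, via 2,2,6-tribromo indanone 7 (not isolated)
Conditions: Br2 (2.1 equiv), AcOH, 50 °C, dark; evaporate; Et3N (1.5 equiv), CH2Cl2, 0 °C to rt
Reagents that add atoms: bromine, BrBr
Why: Acid-catalysed α-bromination occurs twice at C2, the only enolisable position, and E2 loss of HBr across C3–H/C2–Br of the gem-dibromide gives the 2-bromoindenone, the standard bromination–dehydrobromination route to 2-bromoenones.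

Step 5
Reactants: 8 2,6-dibromo-3,7-dimethyl-1-oxo-1H-indene-4-carbaldehyde
Product: 9 2,6-dibromo-4-(1,3-dioxolan-2-yl)-3,7-dimethyl-1H-inden-1-one
Conditions: HOCH2CH2OH (3 equiv), TsOH·H2O (5 mol %), toluene, reflux, Dean–Stark
Reagents that add atoms: ethylene glycol, OCCO
Why: Acid-catalysed acetalisation with azeotropic removal of water should be selective for the aromatic aldehyde, because the C1 ketone is cross-conjugated and shielded by the C7 methyl and the C2 bromine.

Step 6
Reactants: 9 2,6-dibromo-4-(1,3-dioxolan-2-yl)-3,7-dimethyl-1H-inden-1-one; 10 (E)-2-(2-ethoxyvinyl)-4,4,5,5-tetramethyl-1,3,2-dioxaborolane (2.6 equiv)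
Product: 12 4-(1,3-dioxolan-2-yl)-2,6-bis[(E)-2-ethoxyvinyl]-3,7-dimethyl-1H-inden-1-one, via 6-bromo mono-coupling product 11 (not isolated)
Conditions: Pd(OAc)2 (5 mol %), SPhos (10 mol %), K3PO4 (4 equiv), 1,4-dioxane/H2O 10:1, 80 °C
Reagents that add atoms: none
Why: Twofold Suzuki–Miyaura coupling with retention of the (E)-alkenyl geometry, in which the activated C2 vinyl bromide should couple first and the biaryl phosphine lets the methyl-flanked C6 aryl bromide follow, while the acetal is inert to base.

**Lactone**

Step 7
Reactants: 13 hinokitiol (2-hydroxy-4-isopropylcyclohepta-2,4,6-trien-1-one)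
Product: 14 7-bromohinokitiol (7-bromo-2-hydroxy-4-isopropylcyclohepta-2,4,6-trien-1-one)
Conditions: NBS (1.0 equiv), CHCl3, 0 °C to rt
Reagents that add atoms: N-bromosuccinimide, O=C1CCC(=O)N1Br
Why: Electrophilic bromination of tropolones goes to the positions next to the oxygen-bearing carbons, and in hinokitiol C7 is the one of these that is not crowded by the isopropyl group.

Step 8
Reactants: 14 7-bromohinokitiol
Product: 15 7-bromo-4-isopropyl-2-(tosyloxy)cyclohepta-2,4,6-trien-1-one
Conditions: TsCl (1.1 equiv), Et3N (1.5 equiv), CH2Cl2, 0 °C to rt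
Reagents that add atoms: p-toluenesulfonyl chloride, Cc1ccc(cc1)S(Cl)(=O)=O
Why: O-sulfonylation should favour the oxygen remote from the C7 bromine (less hindered and not inductively deactivated), which puts the leaving group on C2 and leaves C1 as the carbonyl; any regioisomer would be removed by chromatography.

Step 9
Reactants: 15 7-bromo-4-isopropyl-2-(tosyloxy)cyclohepta-2,4,6-trien-1-one
Product: 16 4-isopropyl-7-methyl-2-(tosyloxy)cyclohepta-2,4,6-trien-1-one
Conditions: trimethylboroxine (0.5 equiv), Pd(PPh3)4 (5 mol %), K2CO3 (2 equiv), 1,4-dioxane, 90 °C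
Reagents that add atoms: trimethylboroxine, CB1OB(C)OB(C)O1
Why: Suzuki–Miyaura methylation, in which Pd(PPh3)4 should insert into the C–Br bond next to the tropone carbonyl much faster than into the sulfonate C–O bond, and the tosylate should survive carbonate in dioxane.

Step 10
Reactants: 16 4-isopropyl-7-methyl-2-(tosyloxy)cyclohepta-2,4,6-trien-1-one; 17 dimethyl malonate (1.2 equiv)
Product: 19 5-isopropyl-8-methyl-2H-cyclohepta[b]furan-2-one, via 3-methoxycarbonyl lactone 18 (not isolated)
Conditions: NaOMe (2.2 equiv), MeOH, 0 °C to rt; evaporate; 75% aq. H2SO4, 90 °C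
Reagents that add atoms: none
Why: The malonate anion displaces the tosylate at C2 by addition–elimination (C7 is blocked by the methyl group) and the tropone oxygen then acylates itself with one ester to close the lactone, the standard synthesis of 2H-cyclohepta[b]furan-2-ones; hot aqueous sulfuric acid hydrolyses the remaining ester and decarboxylates the acid through protonation at C3.

Step 11
Reactants: 19 5-isopropyl-8-methyl-2H-cyclohepta[b]furan-2-one
Product: 21 5-isopropyl-3,8-dimethyl-2H-cyclohepta[b]furan-2-one, via 3-iodo lactone 20 (not isolated)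
Conditions: NIS (1.05 equiv), CH2Cl2, rt; evaporate; trimethylboroxine (0.5 equiv), PdCl2(dppf) (5 mol %; dppf = 1,1'-bis(diphenylphosphino)ferrocene), K3PO4 (3 equiv), 1,4-dioxane/H2O, 80 °C
Reagents that add atoms: trimethylboroxine, CB1OB(C)OB(C)O1 (N-iodosuccinimide, O=C1CCC(=O)N1I, supplies the iodine of intermediate 20 only)
Why: C3 is the nucleophilic terminus of the heptafulvene-type enol lactone and is iodinated by NIS, and the resulting α-iodo enol lactone is a reactive partner for Suzuki–Miyaura coupling, the one-pot iodination–coupling route to 3-substituted 2H-cyclohepta[b]furan-2-ones.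

**Key step and end game**

Step 12
Reactants: 12 4-(1,3-dioxolan-2-yl)-2,6-bis[(E)-2-ethoxyvinyl]-3,7-dimethyl-1H-inden-1-one; 21 5-isopropyl-3,8-dimethyl-2H-cyclohepta[b]furan-2-one (3 equiv)
Product: 23 4-(1,3-dioxolan-2-yl)-2,6-bis(5-isopropyl-3,8-dimethylazulen-1-yl)-3,7-dimethyl-1H-inden-1-one, via mono-azulene 22 (not isolated)
Conditions: toluene (degassed), sealed tube, 190 °C, argon
Reagents that add atoms: none
Why: The β-carbon of each enol ether (the carbon bonded to the indenone) attacks the electrophilic C8a of the lactone and the developing oxocarbenium carbon is trapped by C3, which amounts to a thermal [8+2] cycloaddition of the heptafulvene-type 8π system to the enol ether 2π bond; the strained bridged lactone then extrudes CO2 and the resulting 1,2-dihydroazulene loses ethanol to aromatise. This is the Yasunami–Takase azulene synthesis from 2H-cyclohepta[b]furan-2-ones and enol ethers, run here once on each arm. Each five-membered ring is closed by an intermolecular two-bond annulation (C8a–C and C3–C formed in the cycloaddition), not by cyclisation of a tether. The sp3 centres of the bridged adducts and dihydroazulenes are transient, so no stereocentre survives in 23. The step needs the orientation that joins the indenone-bearing carbon to C8a next to the C8 methyl, and it needs the enol ether C=C to react in preference to the tetrasubstituted, electron-poor C2=C3 bond of the indenone; the first follows from the matched polarity (nucleophilic enol ether β-carbon, electrophilic oxygen-bearing C8a, nucleophilic C3) and the second from the donor substitution and lower hindrance of the arms. An excess of lactone and acid-free glassware should keep the acetal and the unreacted enol ether intact until both arms have reacted.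

Step 13
Reactants: 23 4-(1,3-dioxolan-2-yl)-2,6-bis(5-isopropyl-3,8-dimethylazulen-1-yl)-3,7-dimethyl-1H-inden-1-one
Product: 24 2,6-bis(5-isopropyl-3,8-dimethylazulen-1-yl)-3,7-dimethyl-1-oxo-1H-indene-4-carbaldehyde
Conditions: 1 M aq. HCl, THF, rt
Reagents that add atoms: water, O
Why: Mild aqueous acid hydrolyses the dioxolane through the benzylic oxocarbenium ion, and since C1 and C3 of both azulenes are substituted, dilute acid can only protonate them reversibly.

**Compound list**

1 | 4-bromotoluene | Cc1ccc(Br)cc1 | starting material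
2 | (E)-crotonoyl chloride | C/C=C/C(Cl)=O | starting material
3 | (E)-1-(5-bromo-2-methylphenyl)but-2-en-1-one | C/C=C/C(=O)c1cc(Br)ccc1C | intermediate
4 | rac-4-bromo-3,7-dimethyl-2,3-dihydro-1H-inden-1-one | CC1CC(=O)c2c(C)ccc(Br)c12 | intermediate
5 | rac-3,7-dimethyl-1-oxo-2,3-dihydro-1H-indene-4-carbaldehyde | CC1CC(=O)c2c(C)ccc(C=O)c12 | intermediate
6 | rac-6-bromo-3,7-dimethyl-1-oxo-2,3-dihydro-1H-indene-4-carbaldehyde | CC1CC(=O)c2c(C)c(Br)cc(C=O)c12 | intermediate
7 | rac-2,2,6-tribromo-3,7-dimethyl-1-oxo-2,3-dihydro-1H-indene-4-carbaldehyde | CC1C(Br)(Br)C(=O)c2c(C)c(Br)cc(C=O)c12 | intermediate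
8 | 2,6-dibromo-3,7-dimethyl-1-oxo-1H-indene-4-carbaldehyde | CC1=C(Br)C(=O)c2c(C)c(Br)cc(C=O)c12 | intermediate
9 | 2,6-dibromo-4-(1,3-dioxolan-2-yl)-3,7-dimethyl-1H-inden-1-one | CC1=C(Br)C(=O)c2c(C)c(Br)cc(C3OCCO3)c12 | intermediate
10 | (E)-2-(2-ethoxyvinyl)-4,4,5,5-tetramethyl-1,3,2-dioxaborolane | CCO/C=C/B1OC(C)(C)C(C)(C)O1 | starting material
11 | 6-bromo-4-(1,3-dioxolan-2-yl)-2-[(E)-2-ethoxyvinyl]-3,7-dimethyl-1H-inden-1-one | CCO/C=C/C1=C(C)c2c(C3OCCO3)cc(Br)c(C)c2C1=O | intermediate
12 | 4-(1,3-dioxolan-2-yl)-2,6-bis[(E)-2-ethoxyvinyl]-3,7-dimethyl-1H-inden-1-one | CCO/C=C/C1=C(C)c2c(C3OCCO3)cc(/C=C/OCC)c(C)c2C1=O | intermediate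
13 | hinokitiol (2-hydroxy-4-isopropylcyclohepta-2,4,6-trien-1-one) | O=C1C(O)=CC(C(C)C)=CC=C1 | starting material
14 | 7-bromohinokitiol (7-bromo-2-hydroxy-4-isopropylcyclohepta-2,4,6-trien-1-one) | O=C1C(O)=CC(C(C)C)=CC=C1Br | intermediate
15 | 7-bromo-4-isopropyl-2-(tosyloxy)cyclohepta-2,4,6-trien-1-one | O=C1C(OS(=O)(=O)c2ccc(C)cc2)=CC(C(C)C)=CC=C1Br | intermediate
16 | 4-isopropyl-7-methyl-2-(tosyloxy)cyclohepta-2,4,6-trien-1-one | O=C1C(OS(=O)(=O)c2ccc(C)cc2)=CC(C(C)C)=CC=C1C | intermediate
17 | dimethyl malonate | COC(=O)CC(=O)OC | starting material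
18 | methyl 5-isopropyl-8-methyl-2-oxo-2H-cyclohepta[b]furan-3-carboxylate | COC(=O)C1=C2C=C(C(C)C)C=CC(C)=C2OC1=O | intermediate
19 | 5-isopropyl-8-methyl-2H-cyclohepta[b]furan-2-one | O=C1C=C2C=C(C(C)C)C=CC(C)=C2O1 | intermediate
20 | 3-iodo-5-isopropyl-8-methyl-2H-cyclohepta[b]furan-2-one | IC1=C2C=C(C(C)C)C=CC(C)=C2OC1=O | intermediate
21 | 5-isopropyl-3,8-dimethyl-2H-cyclohepta[b]furan-2-one | CC1=C2C=C(C(C)C)C=CC(C)=C2OC1=O | intermediate
22 | 4-(1,3-dioxolan-2-yl)-2-[(E)-2-ethoxyvinyl]-6-(5-isopropyl-3,8-dimethylazulen-1-yl)-3,7-dimethyl-1H-inden-1-one | CCO/C=C/C1=C(C)c2c(C3OCCO3)cc(-c3cc(C)c4cc(C(C)C)ccc(C)c3-4)c(C)c2C1=O | intermediate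
23 | 4-(1,3-dioxolan-2-yl)-2,6-bis(5-isopropyl-3,8-dimethylazulen-1-yl)-3,7-dimethyl-1H-inden-1-one | CC1=C(c2cc(C)c3cc(C(C)C)ccc(C)c2-3)C(=O)c2c(C)c(-c3cc(C)c4cc(C(C)C)ccc(C)c3-4)cc(C3OCCO3)c21 | intermediate
24 | 2,6-bis(5-isopropyl-3,8-dimethylazulen-1-yl)-3,7-dimethyl-1-oxo-1H-indene-4-carbaldehyde | CC1=C(c2cc(C)c3cc(C(C)C)ccc(C)c2-3)C(=O)c2c(C)c(-c3cc(C)c4cc(C(C)C)ccc(C)c3-4)cc(C=O)c21 | target

**Totals**

Total step count: 13 steps.
Longest linear sequence: 8 steps (steps 1 to 6, then 12 and 13). The lactone branch (steps 7 to 11) joins at step 12.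

**Steps most likely to fail**

Step 12. The cycloaddition may stall, because the enol ether arms are hindered and only moderately nucleophilic while the lactone is deactivated by its two methyl groups. Long heating could then let the dienyl ether arm at C2 polymerise, or the cascade could stop after one arm. The fallback attaches ready-made azulenes and sets out from dibromide 9. Purchased guaiazulene F1 would be brominated at C3 with NBS (hexane, 0 °C) to the labile 3-bromoguaiazulene F2. This would be converted at once by Miyaura borylation (B2pin2, PdCl2(dppf), KOAc, 1,4-dioxane, 80 °C) into 2-(5-isopropyl-3,8-dimethylazulen-1-yl)-4,4,5,5-tetramethyl-1,3,2-dioxaborolane F3. Twofold Suzuki–Miyaura coupling of F3 with 9 (Pd(OAc)2, SPhos, K3PO4) comes back to the route at acetal 23.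

Step 10. Addition–elimination at C2 may be slow, since the bulky stabilised carbanion must attack a carbon of a tropone whose other α-position is blocked. Methoxide could then cleave the sulfonate at sulfur and return the tropolone. The fallback forms the C–C bond by cross-coupling and sets out from tosylate 16. A palladium-catalysed Negishi-type coupling with the Reformatsky reagent of ethyl 2-bromopropanoate (Zn, THF; Pd(OAc)2, XPhos, 60 °C) would give ethyl 2-(3-isopropyl-6-methyl-7-oxocyclohepta-1,3,5-trien-1-yl)propanoate F4. NaOEt in EtOH would then close the lactone by attack of the tropone oxygen on the ester. This comes back to the route at lactone 21 and makes step 11 unnecessary.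

Step 9. Methyl transfer may be accompanied by insertion of palladium into the troponyl sulfonate or by its hydrolysis under the basic conditions. The fallback installs the methyl group before the leaving group and sets out from hinokitiol 13. Mannich aminomethylation at C7 (morpholine, aqueous formaldehyde, MeOH) would give 2-hydroxy-4-isopropyl-7-(morpholin-4-ylmethyl)cyclohepta-2,4,6-trien-1-one F5. Hydrogenolysis of its benzylic-type C–N bond (H2, Pd/C, AcOH, 50 °C), as with phenolic Mannich bases, would give 7-methylhinokitiol F6. Tosylation of F6 under the conditions of step 8 comes back to the route at tosylate 16.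

Further compounds
F1 | step 12 | guaiazulene (7-isopropyl-1,4-dimethylazulene, purchased) | Cc1ccc2c(C)ccc(C(C)C)cc1-2
F2 | step 12 | 3-bromoguaiazulene (3-bromo-7-isopropyl-1,4-dimethylazulene) | Cc1cc(Br)c2c(C)ccc(C(C)C)cc1-2
F3 | step 12 | 2-(5-isopropyl-3,8-dimethylazulen-1-yl)-4,4,5,5-tetramethyl-1,3,2-dioxaborolane | Cc1cc(B3OC(C)(C)C(C)(C)O3)c2c(C)ccc(C(C)C)cc1-2
F4 | step 10 | rac-ethyl 2-(3-isopropyl-6-methyl-7-oxocyclohepta-1,3,5-trien-1-yl)propanoate | CCOC(=O)C(C)C1=CC(C(C)C)=CC=C(C)C1=O
F5 | step 9 | 2-hydroxy-4-isopropyl-7-(morpholin-4-ylmethyl)cyclohepta-2,4,6-trien-1-one | O=C1C(O)=CC(C(C)C)=CC=C1CN1CCOCC1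
F6 | step 9 | 7-methylhinokitiol (2-hydroxy-4-isopropyl-7-methylcyclohepta-2,4,6-trien-1-one) | O=C1C(O)=CC(C(C)C)=CC=C1C
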